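Its constants were drawn at random within sensible limits; the rest is arithmetic.

- Intermediate A cannot become product directly: the arrow into product starts at substrate, so I kept books on the substrate charge and entered each fraction as it left substrate, and on which side.

| setting | winter | dawn | autumn |
|---|---|---|---|
| substrate | 0.50 M | 0.50 M | 0.50 M |
| reagent | 0.500 M | 0.500 M | 0.500 M |
| temperature | 95 °C | 110 °C | 125 °C |
| time | 50 min | 50 min | 50 min |

* the flask that comes out highest in amount of product, in percent of the substrate charged, or "all alike" when all lie within 1.5 percentage points (winter / dawn / autumn / all alike)
* product at the end, in percent of the substrate charged, winter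
* product at the end, in percent of the substrate charged, dawn
* product at the end, in percent of the substrate charged, autumn

- constants are those at 110 °C; use the activation energies and enthalpies for any other temperature

    intermediate C → intermediate D (k1 = 9.47 × 10⁻⁴ /min, Ea1 = 114 kJ/mol)
    reagent + intermediate A ⇌ intermediate B (K2 = 3.1 /M, k2 = 0.00810 /M/min, Ea2 = 88.0 kJ/mol, ΔH2 = 21.0 kJ/mol)
    substrate ⇌ intermediate A (K3 = 2.2, k3 = 0.0111 /min, Ea3 = 112 kJ/mol, ΔH3 = −5.00 kJ/mol)
    intermediate D ⇌ intermediate E (K4 = 2.91, k4 = 0.0185 /min, Ea4 = 122 kJ/mol, ΔH4 = −23.0 kJ/mol)
    reagent + intermediate B → intermediate C (k5 = 0.00780 /M/min, Ea5 = 95.0 kJ/mol)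
    substrate → product (k6 = 0.00704 /min, Ea6 = 108 kJ/mol)
    (constants at 110 °C)

- First entry, the branch: at dawn, substrate left for intermediate A with k3 and for product with k6, the former being the larger. I carried one quantity, the leak share, k6 over k3 + k6, the fraction of departing substrate booked to product (the selectivity at this branch), 38.8 %.
- Temperature: the activation energy of step 3 exceeds that of step 6 by 4.00 kJ/mol, so I held the leak share for the three flasks and let temperature act on the clock. Step 6 speeds up 14-fold from winter to autumn, so I took a factor of 3.78 between neighbouring flasks, for both steps.
- Second entry, the departures: at dawn, substrate left with the constant 0.0181 /min, so over 50 min the fraction departed was 59.5 %. Multiplied by the leak share, this first pass booked 23.1 % to product at dawn and 8.28 % in winter.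
- Third entry, intermediate A: at dawn it went on to intermediate B with k2 times the reagent charge, 0.00405 /min, slower than substrate departed. It returned to substrate at k3/K3, 0.00505 /min, a credit my first pass omitted.
- Size of that credit: the return constant times the run length was 0.253 at dawn and 0.953 in autumn, larger in the hot flask.
- Closing the books for autumn, I committed to a floor. The first pass gave 37.5 %, with the return credit, which I did not size further, to come on top. My first-pass figures put autumn highest.
- The forecast named autumn, with 8.1 % for winter, 24.3 % for dawn and 46.5 % for autumn, on the ground that “Product forms only by the first-order leak from substrate”.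
- The simulation gave 7.94 % for winter, 23.6 % for dawn and 44.0 % for autumn, with autumn highest, so autumn stood above my floor.
- The leak share times the autumn conversion of 87.3 % booked 33.9 %, while the autumn flask held 44.0 %, a gap of 10 percentage points. Taking away the conversion of substrate into intermediate A, both ways, lifted autumn product to 71.7 %, and a run of 500 min lifted it to 74.2 %: the detour and the length of the run held it down together. For dawn read at 80 min, the same first pass booked 29.7 %, and that flask held 31.2 %.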